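## Retrosynthetic overview

1. Target 1: rings A and B are disconnected together and last, by a proton-initiated, catalyst-controlled cationic bicyclization of an open-chain isomer that already carries the finished side chain (cascade ends by loss of H-9).
2. Terpenoid part: (2E,6E)-farnesyl bromide 2 → (silane 3) → homofarnesol 4 → bromide 5 (one-carbon homologation).
3. Lactone part with both side-chain stereocentres (chiral pool): butenolide 6 → tosylate 7 → trans-hydroxymethyl lactone 8 → (alkoxide 9) → epoxy lactone 10.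
4. Union in one flask: 5 → Grignard reagent 11; propargyl alcohol 12 → alkoxide 13; anti-carbomagnesiation → alkenylmagnesium 14 (fixes the 13Z alkene), which opens 10 at its CH2 → open-chain tetraene 15.
5. Ring order: lactone ring first (from 6, re-formed in 10), then rings A and B together in the final step 15 → 1.

Assumption: the target is taken exactly as drawn (5S,10S,16R,17R, 13Z); atom labels follow sesterterpenoid numbering (decalin C1–C10, chain C11–C18, lactone C=O C19, lactone OCH2 C25).

## Route

Step 1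
Reactants: 2 (2E,6E)-farnesyl bromide
Product: 4 (3E,7E)-homofarnesol, via homofarnesyl(isopropoxy)dimethylsilane 3 (not isolated)
Conditions: ClMgCH2SiMe2(OiPr) (1.3 equiv, prepared beforehand), Li2CuCl4 (3 mol %), THF, 0 °C; then 30% H2O2, KF, KHCO3, THF/MeOH, rt
Reagents that add atoms: (isopropoxydimethylsilyl)methylmagnesium chloride, CC(C)O[Si](C)(C)C[Mg]Cl; hydrogen peroxide, OO
Why: Kochi-type copper-catalysed coupling of the primary allylic bromide occurs at the unhindered α-carbon with the 2E alkene retained, and Tamao oxidation converts C–Si into C–OH; no stereocentre is formed.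

Step 2
Reactants: 4 (3E,7E)-homofarnesol
Product: 5 (3E,7E)-homofarnesyl bromide
Conditions: CBr4, PPh3, CH2Cl2, 0 °C
Reagents that add atoms: tetrabromomethane, BrC(Br)(Br)Br
Why: Appel reaction, SN2 at a primary homoallylic carbon, leaves the three alkenes untouched.

Step 3
Reactants: 6 (S)-5-(hydroxymethyl)furan-2(5H)-one
Product: 7 [(2S)-5-oxo-2,5-dihydrofuran-2-yl]methyl 4-methylbenzenesulfonate
Conditions: TsCl, pyridine, CH2Cl2, 0 °C
Reagents that add atoms: 4-methylbenzenesulfonyl chloride, Cc1ccc(cc1)S(Cl)(=O)=O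
Why: O-sulfonylation of the primary alcohol under weakly basic conditions does not touch the γ-stereocentre, which becomes C16 of the target.

Step 4
Reactants: 7 [(2S)-5-oxo-2,5-dihydrofuran-2-yl]methyl 4-methylbenzenesulfonate
Product: 8 [(2S,3R)-3-(hydroxymethyl)-5-oxooxolan-2-yl]methyl 4-methylbenzenesulfonate
Conditions: Ph2CO (10 mol %), MeOH (0.05 M, degassed), hν 350 nm, rt
Reagents that add atoms: methanol, CO
Why: Benzophenone-sensitised radical conjugate addition of the hydroxymethyl radical to the butenolide β-carbon occurs anti to the CH2OTs group, setting the new stereocentre (C17, R) trans to C16.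

Step 5
Reactants: 8 [(2S,3R)-3-(hydroxymethyl)-5-oxooxolan-2-yl]methyl 4-methylbenzenesulfonate
Product: 10 (4R)-4-[(2S)-oxiran-2-yl]oxolan-2-one, via translactonised sodium alkoxide 9 (not isolated)
Conditions: NaH (1.05 equiv), THF (0.02 M), 0 °C → rt
Reagents that add atoms: none
Why: Intramolecular transesterification (translactonization) of the primary alkoxide onto the lactone carbonyl frees the C16 alkoxide, which closes the epoxide irreversibly on CH2OTs (Williamson 3-exo-tet); the C16–O bond is never broken (retention), and direct attack of the primary alkoxide on CH2OTs would need a trans-fused bicyclo[3.3.0] ring.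

Step 6
Reactants: 5 (3E,7E)-homofarnesyl bromide; 12 propargyl alcohol; 10 (4R)-4-[(2S)-oxiran-2-yl]oxolan-2-one
Product: 15 (4R)-4-[(1R,3Z,7E,11E)-1-hydroxy-4-(hydroxymethyl)-8,12,16-trimethylheptadeca-3,7,11,15-tetraen-1-yl]oxolan-2-one, via homofarnesylmagnesium bromide 11 (not isolated), via chloromagnesium prop-2-yn-1-olate 13 (not isolated), via (Z)-alkenylmagnesium species 14 (not isolated)
Conditions: 5, Mg, THF, rt (1.3 equiv); 12, i-PrMgCl (1.0 equiv), THF, −20 °C (1.2 equiv); combine, CuI (10 mol %), −10 °C → rt, 4 h; then 10 (1.0 equiv), −30 → −10 °C; aq. NH4Cl at −30 °C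
Reagents that add atoms: none
Why: CuI-catalysed anti-carbomagnesiation of the propargylic alkoxide places homofarnesyl on C13 and magnesium on C14 cis to CH2O (five-membered chelate), and copper-catalysed opening of the terminal epoxide at CH2 keeps that geometry (13Z) and leaves C16 untouched; at −30 °C this is faster than Grignard addition to the lactone or acyl migration of the magnesium alkoxide.

Step 7
Reactants: 15 (4R)-4-[(1R,3Z,7E,11E)-1-hydroxy-4-(hydroxymethyl)-8,12,16-trimethylheptadeca-3,7,11,15-tetraen-1-yl]oxolan-2-one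
Product: 1 (4R)-4-{(1R,3Z)-1-hydroxy-4-(hydroxymethyl)-6-[(4aS,8aS)-2,5,5,8a-tetramethyl-3,4,4a,5,6,7,8,8a-octahydronaphthalen-1-yl]hex-3-en-1-yl}oxolan-2-one
Conditions: IDPi acid [(3,3′-Ar2-1,1′-binaphthalene-2,2′-diyl-O,O′)P(=NSO2CF3)]2NH (Ar = 3,5-(CF3)2C6H3; the enantiomer that gives (−)-ambrox from 4 in a control run), 5 mol %, (CF3)3COH/CH2Cl2 9:1, −30 °C, 48 h; chromatography removes the minor decalin diastereomer
Reagents that add atoms: none
Why: Proposed new method: the confined chiral acid protonates the terminal trisubstituted alkene of the chair–chair-folded homofarnesyl segment on the same face as in homofarnesol → (−)-ambrox (which has the 5S,10S decalin needed here), and anti additions across the two E-alkenes (Stork–Eschenmoser) give the trans-fused C8 cation; that cation has no hetero-nucleophile within reach (the CH2OH oxygen would have to close a seven-membered ring) and only an inductively deactivated, fluoroalcohol-hydrogen-bonded C13=C14 alkene nearby, so it loses the axial 9α-H to the counter-anion to give the tetrasubstituted C8=C9 alkene, which is also the thermodynamic isomer, while C16, C17 and the lactone are not involved; the closest known reactions are the IDPi-catalysed bicyclization of homofarnesol to ambrox, BINOL·SnCl4-type enantioselective polyene cyclizations that end by proton loss, and superacid bicyclizations of polyprenoids that stop at a deactivated alkene.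

## Compound list

1 | (4R)-4-{(1R,3Z)-1-hydroxy-4-(hydroxymethyl)-6-[(4aS,8aS)-2,5,5,8a-tetramethyl-3,4,4a,5,6,7,8,8a-octahydronaphthalen-1-yl]hex-3-en-1-yl}oxolan-2-one | CC1=C(CC/C(=C/C[C@@H](O)[C@H]2COC(=O)C2)CO)[C@@]2(C)CCCC(C)(C)[C@@H]2CC1 | target
2 | (2E,6E)-farnesyl bromide | CC(C)=CCC/C(C)=C/CC/C(C)=C/CBr | starting material
3 | isopropoxydimethyl[(3E,7E)-4,8,12-trimethyltrideca-3,7,11-trien-1-yl]silane | CC(C)=CCC/C(C)=C/CC/C(C)=C/CC[Si](C)(C)OC(C)C | intermediate
4 | (3E,7E)-homofarnesol, (3E,7E)-4,8,12-trimethyltrideca-3,7,11-trien-1-ol | CC(C)=CCC/C(C)=C/CC/C(C)=C/CCO | intermediate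
5 | (3E,7E)-homofarnesyl bromide, (3E,7E)-1-bromo-4,8,12-trimethyltrideca-3,7,11-triene | CC(C)=CCC/C(C)=C/CC/C(C)=C/CCBr | intermediate
6 | (S)-5-(hydroxymethyl)furan-2(5H)-one | OC[C@H]1OC(=O)C=C1 | starting material
7 | [(2S)-5-oxo-2,5-dihydrofuran-2-yl]methyl 4-methylbenzenesulfonate | Cc1ccc(cc1)S(=O)(=O)OC[C@H]1OC(=O)C=C1 | intermediate
8 | [(2S,3R)-3-(hydroxymethyl)-5-oxooxolan-2-yl]methyl 4-methylbenzenesulfonate (trans) | Cc1ccc(cc1)S(=O)(=O)OC[C@H]1OC(=O)C[C@@H]1CO | intermediate
9 | sodium (1S)-1-[(3R)-5-oxooxolan-3-yl]-2-(tosyloxy)ethan-1-olate | [Na+].[O-][C@H](COS(=O)(=O)c1ccc(C)cc1)[C@H]1COC(=O)C1 | intermediate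
10 | (4R)-4-[(2S)-oxiran-2-yl]oxolan-2-one | O=C1C[C@H](CO1)[C@H]1CO1 | intermediate
11 | (3E,7E)-homofarnesylmagnesium bromide | CC(C)=CCC/C(C)=C/CC/C(C)=C/CC[Mg]Br | intermediate
12 | propargyl alcohol (prop-2-yn-1-ol) | C#CCO | starting material
13 | chloromagnesium prop-2-yn-1-olate | C#CCO[Mg]Cl | intermediate
14 | (Z)-alkenylmagnesium species BrMg–CH=C(homofarnesyl)–CH2–OMgCl, Mg on carbon cis to CH2O | CC(C)=CCC/C(C)=C/CC/C(C)=C/CC/C(=C/[Mg]Br)CO[Mg]Cl | intermediate
15 | (4R)-4-[(1R,3Z,7E,11E)-1-hydroxy-4-(hydroxymethyl)-8,12,16-trimethylheptadeca-3,7,11,15-tetraen-1-yl]oxolan-2-one | CC(C)=CCC/C(C)=C/CC/C(C)=C/CC/C(=C/C[C@@H](O)[C@H]1COC(=O)C1)CO | intermediate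

## Step count and risks

Total: 7 steps. Longest linear sequence: 5 steps (6 → 7 → 8 → 10 → 15 → 1); the terpenoid branch is 4 steps (2 → 4 → 5 → 15 → 1).

Steps most likely to fail:

Step 7 (final bicyclization). Risks are ring C closure through C13=C14, formation of the 7-ene or 8(17)-ene alkene isomers instead of the 8(9)-ene, and weaker facial control than with homofarnesol because the hydroxyl handle is missing. The fallback sets out from 4 and comes back at 1. Homofarnesol 4 is cyclised first, where the chemistry is established (the same IDPi acid in (CF3)3COH, or a squalene–hopene cyclase), to (−)-ambrox F1. Me3SiI made in situ (Me3SiCl, NaI, MeCN, 0 °C → rt) cleaves the tertiary C8–O bond, turns the primary silyl ether into the iodide and, through the HI released, moves the alkene to the tetrasubstituted position, giving (4aS,8aS)-5-(2-iodoethyl)-1,1,4a,6-tetramethyl-1,2,3,4,4a,7,8,8a-octahydronaphthalene F2. Mg in THF gives the bicyclic Grignard reagent F3, which under the conditions of step 6 adds to 13 (CuI) to give the bicyclic (Z)-alkenylmagnesium species F4; this opens 10 and gives 1 directly.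

Step 6 (three-component union). Risks are Grignard attack on the lactone of 10, acyl migration of the C16 magnesium alkoxide to the isomeric lactone, and low reactivity of the chelated alkenylmagnesium. The fallback sets out from 14 and comes back at 15. Intermediate 14 is quenched with I2 (THF, −40 °C) to give (2Z)-3-iodo-2-[(3E,7E)-4,8,12-trimethyltrideca-3,7,11-trien-1-yl]prop-2-en-1-ol F5, which is isolated. F5 and 10 are then joined by nickel-catalysed reductive cross-electrophile coupling (NiCl2(1,2-dimethoxyethane), 4,4′-di-tert-butyl-2,2′-bipyridine, NaI, Et3N·HCl, Mn powder, DMPU, rt). Iodide opens the epoxide at CH2 to (4R)-4-[(1S)-1-hydroxy-2-iodoethyl]oxolan-2-one F6, whose primary C–I bond is coupled with the alkenyl iodide at nickel; no Grignard reagent meets the lactone and no alkoxide is formed.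

Step 4 (photochemical hydroxymethylation). Risks are that the radical addition is established for the silyl ether analogue but not for the sulfonate, and that the anti selectivity could be lower with the smaller CH2OTs group. The fallback sets out from 7 and comes back at 8. The hydroxymethyl group is introduced by polar chemistry: ClMgCH2SiMe2(OiPr), CuBr·SMe2 (20 mol %), THF, −78 °C adds anti to the C5 substituent to give [(2S,3S)-3-{[dimethyl(propan-2-yloxy)silyl]methyl}-5-oxooxolan-2-yl]methyl 4-methylbenzenesulfonate F7. Tamao oxidation under non-basic conditions (mCPBA, KF, DMF, rt) then gives 8.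

## Further compounds

F1 | step 7 | (−)-ambrox, (3aR,5aS,9aS,9bR)-3a,6,6,9a-tetramethyldodecahydronaphtho[2,1-b]furan | O1CC[C@H]2[C@@]1(C)CC[C@H]1C(C)(C)CCC[C@]21C
F2 | step 7 | (4aS,8aS)-5-(2-iodoethyl)-1,1,4a,6-tetramethyl-1,2,3,4,4a,7,8,8a-octahydronaphthalene | CC1=C(CCI)[C@@]2(C)CCCC(C)(C)[C@@H]2CC1
F3 | step 7 | {2-[(4aS,8aS)-2,5,5,8a-tetramethyl-3,4,4a,5,6,7,8,8a-octahydronaphthalen-1-yl]ethyl}magnesium iodide | CC1=C(CC[Mg]I)[C@@]2(C)CCCC(C)(C)[C@@H]2CC1
F4 | step 7 | bicyclic (Z)-alkenylmagnesium species IMg–CH=C(CH2CH2-decalinyl)–CH2–OMgCl | CC1=C(CC/C(=C/[Mg]I)CO[Mg]Cl)[C@@]2(C)CCCC(C)(C)[C@@H]2CC1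
F5 | step 6 | (2Z)-3-iodo-2-[(3E,7E)-4,8,12-trimethyltrideca-3,7,11-trien-1-yl]prop-2-en-1-ol | CC(C)=CCC/C(C)=C/CC/C(C)=C/CC/C(=C/I)CO
F6 | step 6 | (4R)-4-[(1S)-1-hydroxy-2-iodoethyl]oxolan-2-one | IC[C@@H](O)[C@H]1COC(=O)C1
F7 | step 4 | [(2S,3S)-3-{[dimethyl(propan-2-yloxy)silyl]methyl}-5-oxooxolan-2-yl]methyl 4-methylbenzenesulfonate | Cc1ccc(cc1)S(=O)(=O)OC[C@H]1OC(=O)C[C@@H]1C[Si](C)(C)OC(C)C
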